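**Retrosynthetic overview**
1. The target (21) comes from bis-epoxy alkene 19 in one cascade: oxepane C–O bond (ring A), then cyclohexane C–C bond (ring B), then the tertiary C–O bond on ring B.
2. 19 is cut at the CH2–CH= bond of the linker into vinyl decalinol 11 and bis-epoxy iodoalkene 17 (B-alkyl Suzuki–Miyaura coupling).
3. 17 comes from (E)-geranylacetone: alkyne, carboalumination/iodination, Shi epoxidation.
4. 11 comes from 4,4-dimethylcyclohexenone (ring D) and a 2-silyloxydiene by an enantioselective endo Diels–Alder reaction (ring C); its tertiary alcohol is made by C–O formation (Markovnikov hydration of an exocyclic alkene).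
5. Ring order: D (bought), C (step 3), then A and B together (step 13).

**Assumptions**
- Locants in names: right half as 1,4,4a,5,6,7,8,8a-octahydronaphthalene (C1 carries the side chain, C2=C3 is the ring alkene, C5 the carbinol carbon, C8 the gem-dimethyl carbon); left half as decahydro-1-benzoxepine.
- The sense of induction of the oxazaborolidinium catalyst in step 3 is assumed, not derived; if the antipode of 6 forms, the catalyst from (R)-diphenylprolinol is used.
- (E)-Geranylacetone of high isomeric purity is used.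

**Route**

Step 1
Reactants: 1 4-chlorobutanoyl chloride; 2 trimethyl(vinyl)silane
Product: 3 6-chlorohex-1-en-3-one
Conditions: AlCl3, CH2Cl2, −30 → 0 °C; aq NaHCO3
Reagents that add atoms: none
Why: Friedel–Crafts-type ipso acylation of the vinylsilane (β-silyl cation control) replaces silicon by the acyl group and gives the vinyl ketone without touching the primary chloride, and no stereocentre is formed.

Step 2
Reactants: 3 6-chlorohex-1-en-3-one
Product: 4 (Z)-[(6-chlorohexa-1,3-dien-3-yl)oxy]tri(propan-2-yl)silane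
Conditions: i-Pr3SiOTf, Et3N, Et2O, 0 °C
Reagents that add atoms: triisopropylsilyl trifluoromethanesulfonate, CC(C)[Si](C(C)C)(C(C)C)OS(=O)(=O)C(F)(F)F
Why: Soft enolisation of the alkyl vinyl ketone (silyl triflate with a tertiary amine) gives the 2-silyloxydiene as the Z enol ether, which places the chloroethyl chain on the outside of the diene terminus.

Step 3
Reactants: 4 (Z)-[(6-chlorohexa-1,3-dien-3-yl)oxy]tri(propan-2-yl)silane; 5 4,4-dimethylcyclohex-2-en-1-one
Product: 6 (1S,4aS,8aR)-1-(2-chloroethyl)-8,8-dimethyl-2-[(triisopropylsilyl)oxy]-1,4,4a,5,6,7,8,8a-octahydronaphthalen-5-one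
Conditions: (S)-tetrahydro-3,3-diphenyl-1-(2-methylphenyl)-1H,3H-pyrrolo[1,2-c][1,3,2]oxazaborole (20 mol %), HNTf2 (18 mol %), CH2Cl2, −40 °C
Reagents that add atoms: none
Why: Catalytic enantioselective Diels–Alder reaction in which the silyloxy group makes the substituted diene terminus the nucleophilic end so that it bonds to the enone β-carbon next to the gem-dimethyl group, the endo transition state gives the cis ring fusion with the chloroethyl chain cis to both ring-fusion substituents, and the protonated oxazaborolidine shields one face of the bound enone so that the diene adds to the Re face of the β-carbon, which fixes C1, C4a and C8a.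

Step 4
Reactants: 6 (1S,4aS,8aR)-1-(2-chloroethyl)-8,8-dimethyl-2-[(triisopropylsilyl)oxy]-1,4,4a,5,6,7,8,8a-octahydronaphthalen-5-one
Product: 7 (1S,4aS,8aS)-1-(2-chloroethyl)-8,8-dimethyl-5-methylidene-2-[(triisopropylsilyl)oxy]-1,4,4a,5,6,7,8,8a-octahydronaphthalene
Conditions: Cp2TiMe2, toluene, 65 °C, dark
Reagents that add atoms: dimethyltitanocene, [CH3-].[CH3-].[Ti+4].c1cc[cH-]c1.c1cc[cH-]c1
Why: Petasis methylenation transfers CH2 under non-basic conditions, so the ketone becomes the exocyclic alkene without epimerising the adjacent ring-fusion centre C4a or cleaving the silyl enol ether.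

Step 5
Reactants: 7 (1S,4aS,8aS)-1-(2-chloroethyl)-8,8-dimethyl-5-methylidene-2-[(triisopropylsilyl)oxy]-1,4,4a,5,6,7,8,8a-octahydronaphthalene
Product: 8 (1S,4aS,8aS)-1-(2-chloroethyl)-8,8-dimethyl-5-methylidene-1,4,4a,5,6,7,8,8a-octahydronaphthalen-2-yl trifluoromethanesulfonate
Conditions: CsF, PhNTf2, DME, 23 °C
Reagents that add atoms: N-phenylbis(trifluoromethanesulfonimide), O=S(=O)(N(c1ccccc1)S(=O)(=O)C(F)(F)F)C(F)(F)F
Why: Fluoride releases the regiodefined enolate from the silyl enol ether and the triflimide traps it on oxygen at once (enol triflate formation), so the C2=C3 position is kept and C1 is not enolised.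

Step 6
Reactants: 8 (1S,4aS,8aS)-1-(2-chloroethyl)-8,8-dimethyl-5-methylidene-1,4,4a,5,6,7,8,8a-octahydronaphthalen-2-yl trifluoromethanesulfonate
Product: 9 (1S,4aS,5S,8aS)-1-(2-chloroethyl)-5-hydroxy-5,8,8-trimethyl-1,4,4a,5,6,7,8,8a-octahydronaphthalen-2-yl trifluoromethanesulfonate
Conditions: Mn(dpm)3 (10 mol %), PhSiH3, O2 (1 atm), i-PrOH/CH2Cl2, 0 °C
Reagents that add atoms: dioxygen, O=O
Why: Mukaiyama hydration (metal-hydride hydrogen atom transfer) is Markovnikov and selective for the 1,1-disubstituted alkene over the electron-poor enol triflate, and the planar tertiary C5 radical is expected to take up oxygen on the convex face of the cis-fused bicycle (the face of the ring-fusion hydrogens, the concave face being screened by the axial C1 substituent), which sets C5 with the hydroxyl cis to H-4a, the epimer that methyl addition to ketone 6 would not be expected to give.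

Step 7
Reactants: 9 (1S,4aS,5S,8aS)-1-(2-chloroethyl)-5-hydroxy-5,8,8-trimethyl-1,4,4a,5,6,7,8,8a-octahydronaphthalen-2-yl trifluoromethanesulfonate
Product: 10 (1S,4aS,5S,8aR)-1-(2-chloroethyl)-2,5,8,8-tetramethyl-1,4,4a,5,6,7,8,8a-octahydronaphthalen-5-ol
Conditions: MeMgBr (3.5 equiv), Fe(acac)3 (5 mol %), THF/NMP, −30 °C
Reagents that add atoms: methylmagnesium bromide, C[Mg]Br
Why: Iron-catalysed Kumada-type cross-coupling of the alkenyl triflate installs the vinylic methyl group at low temperature while the primary chloride and the deprotonated tertiary alcohol are left alone, and no stereocentre changes.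

Step 8
Reactants: 10 (1S,4aS,5S,8aR)-1-(2-chloroethyl)-2,5,8,8-tetramethyl-1,4,4a,5,6,7,8,8a-octahydronaphthalen-5-ol
Product: 11 (1S,4aS,5S,8aR)-1-ethenyl-2,5,8,8-tetramethyl-1,4,4a,5,6,7,8,8a-octahydronaphthalen-5-ol
Conditions: KOt-Bu, DMSO, 23 °C
Reagents that add atoms: none
Why: E2 dehydrochlorination of the primary chloride with a bulky alkoxide gives the terminal vinyl group, and it is done only now because a vinyl group at C1 would be a radical acceptor in step 6.

Step 9
Reactants: 12 (5E)-6,10-dimethylundeca-5,9-dien-2-one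
Product: 14 (5E)-6,10-dimethylundeca-5,9-dien-1-yne, via enol phosphate 13 (not isolated)
Conditions: LiN(i-Pr)2, THF, −78 °C; ClP(O)(OEt)2; LiN(i-Pr)2 (2.3 equiv), −78 → 23 °C
Reagents that add atoms: none
Why: One-flask conversion of a methyl ketone into a terminal alkyne by kinetic enol phosphate formation at the methyl group and base-induced elimination of phosphate, which leaves the trisubstituted E alkene untouched.

Step 10
Reactants: 14 (5E)-6,10-dimethylundeca-5,9-dien-1-yne
Product: 16 (1E,5E)-1-iodo-2,6,10-trimethylundeca-1,5,9-triene, via alkenylalane 15 (not isolated)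
Conditions: Me3Al, Cp2ZrCl2 (25 mol %), CH2Cl2, 23 °C; I2, THF, −30 °C
Reagents that add atoms: trimethylaluminium, C[Al](C)C; iodine, II
Why: Zirconium-catalysed Negishi carboalumination adds methyl and aluminium syn across the terminal alkyne with methyl on the internal carbon, and iodinolysis with retention gives the E trisubstituted iodoalkene.

Step 11
Reactants: 16 (1E,5E)-1-iodo-2,6,10-trimethylundeca-1,5,9-triene
Product: 17 (2S,3S)-2-{2-[(2S)-3,3-dimethyloxiran-2-yl]ethyl}-3-[(3E)-4-iodo-3-methylbut-3-en-1-yl]-2-methyloxirane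
Conditions: L-fructose-derived Shi ketone (30 mol % per alkene), KHSO5 (as 2KHSO5·KHSO4·K2SO4), K2CO3, Bu4NHSO4, MeCN/CH2(OMe)2/aq Na2B4O7–Na2EDTA, 0 °C
Reagents that add atoms: potassium peroxymonosulfate, [K+].[O-]S(=O)(=O)OO
Why: Shi asymmetric epoxidation through the spiro dioxirane transition state epoxidises the two electron-rich trisubstituted alkenes under reagent control to the S,S and S epoxides, while the iodine-deactivated alkene is left.

Step 12
Reactants: 11 (1S,4aS,5S,8aR)-1-ethenyl-2,5,8,8-tetramethyl-1,4,4a,5,6,7,8,8a-octahydronaphthalen-5-ol; 17 (2S,3S)-2-{2-[(2S)-3,3-dimethyloxiran-2-yl]ethyl}-3-[(3E)-4-iodo-3-methylbut-3-en-1-yl]-2-methyloxirane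
Product: 19 (1S,4aS,5S,8aR)-1-[(3E)-6-[(2S,3S)-3-{2-[(2S)-3,3-dimethyloxiran-2-yl]ethyl}-3-methyloxiran-2-yl]-4-methylhex-3-en-1-yl]-2,5,8,8-tetramethyl-1,4,4a,5,6,7,8,8a-octahydronaphthalen-5-ol, via B-alkyl-9-BBN borane 18 (not isolated)
Conditions: 9-BBN, THF, 23 °C; then 17, Pd(dppf)Cl2 (5 mol %), AsPh3, Cs2CO3, DMF/H2O, 23 °C
Reagents that add atoms: none
Why: B-alkyl Suzuki–Miyaura coupling in which 9-BBN hydroborates only the monosubstituted vinyl group at its terminus and the alkylborane couples with the iodoalkene with retention of the E geometry, under mild basic conditions that are expected to tolerate the epoxides and the free tertiary alcohol.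

Step 13
Reactants: 19 (1S,4aS,5S,8aR)-1-[(3E)-6-[(2S,3S)-3-{2-[(2S)-3,3-dimethyloxiran-2-yl]ethyl}-3-methyloxiran-2-yl]-4-methylhex-3-en-1-yl]-2,5,8,8-tetramethyl-1,4,4a,5,6,7,8,8a-octahydronaphthalen-5-ol
Product: 21 target, via tris(trimethylsilyl) ether 20 (not isolated)
Conditions: Me3SiOTf (1.5 equiv), (Me3Si)2O (30 equiv), 2,6-di-tert-butyl-4-methylpyridine, CH2Cl2, −78 °C; then Bu4NF, THF, 0 °C
Reagents that add atoms: hexamethyldisiloxane, C[Si](C)(C)O[Si](C)(C)C
Why: Proposed new method: silylium-relay hydrative termination of an epoxide-opening cascade, in which Me3SiOTf silylates the terminal epoxide, the internal epoxide oxygen attacks its tertiary carbon to give a bicyclic epoxonium ion (the oxepane C–O bond, C3 and C9a keeping the S configuration of the epoxides), the trisubstituted alkene opens this ion at its tertiary carbon with inversion through a chair transition state (C5a, trans ring fusion, equatorial side chain at C6), and the resulting tertiary carbenium ion, which the hindered pyridine is too bulky to deprotonate and which has no internal nucleophile left, is captured by the weakly nucleophilic oxygen of hexamethyldisiloxane anti to the new C–C bond on the equatorial face away from the axial angular methyl group (C7), the bis-silyloxonium ion then handing Me3Si+ back to the chain so that a tertiary silyl ether forms instead of an alkene mixture; the closest known reactions are Me3SiOTf-promoted epoxide–alkene cascades that end in alkenes, ketones (enol silane terminators) or exocyclic alkenes (allylsilane terminators) and the Me3SiOTf-catalysed transfer of silyl-bound oxygen nucleophiles to oxocarbenium ions.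

**Compound list**
1 | 4-chlorobutanoyl chloride | ClCCCC(Cl)=O | starting material
2 | trimethyl(vinyl)silane | C=C[Si](C)(C)C | starting material
3 | 6-chlorohex-1-en-3-one | ClCCCC(=O)C=C | intermediate
4 | (Z)-[(6-chlorohexa-1,3-dien-3-yl)oxy]tri(propan-2-yl)silane | ClCC/C=C(\O[Si](C(C)C)(C(C)C)C(C)C)C=C | intermediate
5 | 4,4-dimethylcyclohex-2-en-1-one | CC1(C)CCC(=O)C=C1 | starting material
6 | (1S,4aS,8aR)-1-(2-chloroethyl)-8,8-dimethyl-2-[(triisopropylsilyl)oxy]-1,4,4a,5,6,7,8,8a-octahydronaphthalen-5-one (cis-fused) | CC(C)[Si](C(C)C)(C(C)C)OC1=CC[C@H]2[C@@H]([C@@H]1CCCl)C(C)(C)CCC2=O | intermediate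
7 | (1S,4aS,8aS)-1-(2-chloroethyl)-8,8-dimethyl-5-methylidene-2-[(triisopropylsilyl)oxy]-1,4,4a,5,6,7,8,8a-octahydronaphthalene | CC(C)[Si](C(C)C)(C(C)C)OC1=CC[C@H]2[C@@H]([C@@H]1CCCl)C(C)(C)CCC2=C | intermediate
8 | (1S,4aS,8aS)-1-(2-chloroethyl)-8,8-dimethyl-5-methylidene-1,4,4a,5,6,7,8,8a-octahydronaphthalen-2-yl trifluoromethanesulfonate | O=S(=O)(OC1=CC[C@H]2[C@@H]([C@@H]1CCCl)C(C)(C)CCC2=C)C(F)(F)F | intermediate
9 | (1S,4aS,5S,8aS)-1-(2-chloroethyl)-5-hydroxy-5,8,8-trimethyl-1,4,4a,5,6,7,8,8a-octahydronaphthalen-2-yl trifluoromethanesulfonate | O=S(=O)(OC1=CC[C@H]2[C@@H]([C@@H]1CCCl)C(C)(C)CC[C@]2(C)O)C(F)(F)F | intermediate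
10 | (1S,4aS,5S,8aR)-1-(2-chloroethyl)-2,5,8,8-tetramethyl-1,4,4a,5,6,7,8,8a-octahydronaphthalen-5-ol | CC1=CC[C@H]2[C@@H]([C@@H]1CCCl)C(C)(C)CC[C@]2(C)O | intermediate
11 | (1S,4aS,5S,8aR)-1-ethenyl-2,5,8,8-tetramethyl-1,4,4a,5,6,7,8,8a-octahydronaphthalen-5-ol | CC1=CC[C@H]2[C@@H]([C@@H]1C=C)C(C)(C)CC[C@]2(C)O | intermediate
12 | (5E)-6,10-dimethylundeca-5,9-dien-2-one ((E)-geranylacetone) | CC(=O)CC/C=C(\C)CCC=C(C)C | starting material
13 | diethyl (5E)-6,10-dimethylundeca-1,5,9-trien-2-yl phosphate | C=C(OP(=O)(OCC)OCC)CC/C=C(\C)CCC=C(C)C | intermediate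
14 | (5E)-6,10-dimethylundeca-5,9-dien-1-yne | C#CCC/C=C(\C)CCC=C(C)C | intermediate
15 | dimethyl[(1E,5E)-2,6,10-trimethylundeca-1,5,9-trien-1-yl]aluminium | C[Al](C)/C=C(\C)CC/C=C(\C)CCC=C(C)C | intermediate
16 | (1E,5E)-1-iodo-2,6,10-trimethylundeca-1,5,9-triene | I/C=C(\C)CC/C=C(\C)CCC=C(C)C | intermediate
17 | (2S,3S)-2-{2-[(2S)-3,3-dimethyloxiran-2-yl]ethyl}-3-[(3E)-4-iodo-3-methylbut-3-en-1-yl]-2-methyloxirane | I/C=C(\C)CC[C@@H]1O[C@@]1(C)CC[C@@H]1OC1(C)C | intermediate
18 | 9-{2-[(1S,4aS,5S,8aR)-5-hydroxy-2,5,8,8-tetramethyl-1,4,4a,5,6,7,8,8a-octahydronaphthalen-1-yl]ethyl}-9-borabicyclo[3.3.1]nonane | CC1=CC[C@H]2[C@@H]([C@@H]1CCB1C3CCCC1CCC3)C(C)(C)CC[C@]2(C)O | intermediate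
19 | (1S,4aS,5S,8aR)-1-[(3E)-6-[(2S,3S)-3-{2-[(2S)-3,3-dimethyloxiran-2-yl]ethyl}-3-methyloxiran-2-yl]-4-methylhex-3-en-1-yl]-2,5,8,8-tetramethyl-1,4,4a,5,6,7,8,8a-octahydronaphthalen-5-ol | CC1=CC[C@H]2[C@@H]([C@@H]1CC/C=C(\C)CC[C@@H]1O[C@@]1(C)CC[C@@H]1OC1(C)C)C(C)(C)CC[C@]2(C)O | intermediate
20 | tris(trimethylsilyl) ether of 21 (silyl on the three hydroxyl oxygens) | CC1=CC[C@H]2[C@@H]([C@@H]1CC[C@H]1[C@]3(C)CC[C@H](O[Si](C)(C)C)C(C)(C)O[C@H]3CC[C@]1(C)O[Si](C)(C)C)C(C)(C)CC[C@]2(C)O[Si](C)(C)C | intermediate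
21 | (3S,5aS,6S,7S,9aS)-6-{2-[(1S,4aS,5S,8aR)-5-hydroxy-2,5,8,8-tetramethyl-1,4,4a,5,6,7,8,8a-octahydronaphthalen-1-yl]ethyl}-2,2,5a,7-tetramethyldecahydro-1-benzoxepine-3,7-diol | CC1=CC[C@H]2[C@@H]([C@@H]1CC[C@H]1[C@]3(C)CC[C@H](O)C(C)(C)O[C@H]3CC[C@]1(C)O)C(C)(C)CC[C@]2(C)O | target

**Step count**
Total: 13 steps. Longest linear sequence: 10 steps (steps 1–8, 12, 13).

**Steps most likely to fail, with fallbacks**

Step 13 (the proposed new termination). The carbenium ion may lose a proton or be intercepted by the ring C alkene instead of being captured by the disiloxane. The fallback uses known chemistry, sets out from alkyne 14 and comes back at 21. Carbocupration of 14 with Me3SiCH2MgCl/CuBr·SMe2 gives the alkenylcopper reagent F1 (not isolated), and iodinolysis gives (1Z,5E)-1-iodo-6,10-dimethyl-2-[(trimethylsilyl)methyl]undeca-1,5,9-triene F2. Shi epoxidation as in step 11 gives the bis-epoxide F3, and B-alkyl Suzuki coupling with borane 18 as in step 12 gives the allylsilane analogue of 19 F4. The established Me3SiOTf/2,6-di-tert-butyl-4-methylpyridine cascade without disiloxane, in which the β-silyl cation collapses to the exocyclic alkene, gives the bis(trimethylsilyl) ether F5 (not isolated) and, after Bu4NF, the 7-methylidene diol F6. Oxymercuration with Hg(OAc)2 in THF/H2O gives the organomercurial F7 (not isolated); the 1,1-disubstituted alkene should react far faster than the trisubstituted ring alkene, with water entering on the equatorial face. NaBH4 demercuration then gives 21.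

Step 3 (enantioselective Diels–Alder reaction on a hindered enone). Rate and enantioselectivity are untested for this diene–enone pair. The fallback sets out from 4 and 5 and comes back at 6. The cycloaddition is run with the achiral mixed Lewis acid AlBr3/AlMe3 in toluene/CH2Cl2 at −5 °C, conditions of the kind used for hindered silyloxydiene–enone pairs. This gives the racemic endo adduct, that is 6 together with its enantiomer (1R,4aR,8aS)-1-(2-chloroethyl)-8,8-dimethyl-2-[(triisopropylsilyl)oxy]-1,4,4a,5,6,7,8,8a-octahydronaphthalen-5-one F8. The two are separated by preparative chromatography on a chiral stationary phase; 6 continues and F8 is discarded.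

Step 6 (facial and chemoselectivity of the radical hydration). Trapping of the C5 radical on the wrong face would give the C5 epimer. The fallback sets out from 8 and comes back at 10. mCPBA in CH2Cl2 (NaHCO3, 0 °C) epoxidises only the exocyclic alkene, the enol triflate being inert, from the convex face to give the spiro-epoxide of 8 with oxygen cis to H-4a F9. Fe(acac)3/MeMgBr coupling at −30 °C as in step 7 gives the 2-methyl spiro-epoxide F10. LiAlH4 in Et2O at 0 °C opens the epoxide at its CH2 terminus to give 10.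

**Further compounds**
F1 | step 13 | [(1Z,5E)-6,10-dimethyl-2-[(trimethylsilyl)methyl]undeca-1,5,9-trien-1-yl]copper (magnesium halide complex) | [Cu]/C=C(\C[Si](C)(C)C)CC/C=C(\C)CCC=C(C)C
F2 | step 13 | (1Z,5E)-1-iodo-6,10-dimethyl-2-[(trimethylsilyl)methyl]undeca-1,5,9-triene | I/C=C(\C[Si](C)(C)C)CC/C=C(\C)CCC=C(C)C
F3 | step 13 | (2S,3S)-2-{2-[(2S)-3,3-dimethyloxiran-2-yl]ethyl}-3-{(3Z)-4-iodo-3-[(trimethylsilyl)methyl]but-3-en-1-yl}-2-methyloxirane | I/C=C(\C[Si](C)(C)C)CC[C@@H]1O[C@@]1(C)CC[C@@H]1OC1(C)C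
F4 | step 13 | (1S,4aS,5S,8aR)-1-[(3Z)-6-[(2S,3S)-3-{2-[(2S)-3,3-dimethyloxiran-2-yl]ethyl}-3-methyloxiran-2-yl]-4-[(trimethylsilyl)methyl]hex-3-en-1-yl]-2,5,8,8-tetramethyl-1,4,4a,5,6,7,8,8a-octahydronaphthalen-5-ol | CC1=CC[C@H]2[C@@H]([C@@H]1CC/C=C(\C[Si](C)(C)C)CC[C@@H]1O[C@@]1(C)CC[C@@H]1OC1(C)C)C(C)(C)CC[C@]2(C)O
F5 | step 13 | bis(trimethylsilyl) ether of F6 (silyl on both hydroxyl oxygens) | CC1=CC[C@H]2[C@@H]([C@@H]1CC[C@H]1[C@]3(C)CC[C@H](O[Si](C)(C)C)C(C)(C)O[C@H]3CCC1=C)C(C)(C)CC[C@]2(C)O[Si](C)(C)C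
F6 | step 13 | 7-methylidene analogue of 21 (exocyclic C=CH2 in place of C(CH3)OH on ring B; other stereocentres as in 21) | CC1=CC[C@H]2[C@@H]([C@@H]1CC[C@H]1[C@]3(C)CC[C@H](O)C(C)(C)O[C@H]3CCC1=C)C(C)(C)CC[C@]2(C)O
F7 | step 13 | 7-[(acetoxymercurio)methyl] analogue of 21 (HgOAc on the ring B methyl carbon; stereocentres as in 21) | CC1=CC[C@H]2[C@@H]([C@@H]1CC[C@H]1[C@]3(C)CC[C@H](O)C(C)(C)O[C@H]3CC[C@]1(C[Hg]OC(C)=O)O)C(C)(C)CC[C@]2(C)O
F8 | step 3 | (1R,4aR,8aS)-1-(2-chloroethyl)-8,8-dimethyl-2-[(triisopropylsilyl)oxy]-1,4,4a,5,6,7,8,8a-octahydronaphthalen-5-one (enantiomer of 6) | CC(C)[Si](C(C)C)(C(C)C)OC1=CC[C@@H]2[C@H]([C@H]1CCCl)C(C)(C)CCC2=O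
F9 | step 6 | spiro-epoxide of 8 at C5 (epoxide oxygen cis to H-4a; C1, C4a, C8a as in 8) | O=S(=O)(OC1=CC[C@H]2[C@@H]([C@@H]1CCCl)C(C)(C)CC[C@@]21CO1)C(F)(F)F
F10 | step 6 | 2-methyl spiro-epoxide (F9 with CH3 in place of the triflate group) | CC1=CC[C@H]2[C@@H]([C@@H]1CCCl)C(C)(C)CC[C@@]21CO1
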